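All constants are made up; the flask was simulated.

Take three vessels with equal charges and find which one keeps the largest share of target among the products.

    substrate + target → side product (k1 = 0.215 M⁻¹ min⁻¹)
    target → over-reaction product (k2 = 0.00146 min⁻¹)
    substrate + enzyme → target + enzyme, rate k3*[substrate]*[enzyme]/(1 + ([substrate]/Km3)) (Km3 = 0.238 M, k3 = 4790 M⁻¹ min⁻¹)

the same everywhere: enzyme 20 µM

| run | substrate | time | remark |
|---|---|---|---|
| south-west | 0.20 M (fed, over 80.0 min) | 80 min | all but substrate at the start; substrate goes in evenly over 80.0 min, the run ends at 80 min |
| east | 0.20 M |  | a single well-mixed tank run continuously and read at steady state, 80 min in it on average |
| south-east | 0.20 M | 80 min | everything together in a closed stirred flask, run for 80 min |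

- the set-up with the highest share of target in all that became target or over-reaction product or side product, at the outlet or at the end ("none" if the first two lie within 2 percentage points) (south-west / east / south-east / none)
- share of target in all that became target or over-reaction product or side product, at the outlet or at the end, south-west
- share of target in all that became target or over-reaction product or side product, at the outlet or at the end, east
- share of target in all that became target or over-reaction product or side product, at the outlet or at the end, south-east

- in percentages every species weighs as the substrate in it: one side product counts as two
- the stated concentrations are those of everything mixed, before any reaction; amounts are the same in each set-up
- the feed brings no volume worth counting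
- run time (south-west): 80 min

In south-west the enzyme has to keep pace with a feed of 0.00250 M min⁻¹, and at low [substrate] it offers a pseudo-first-order constant of 0.0958 min⁻¹. With the brake in its rate law included, the balance holds [substrate] near

0.0293 M.

So target's side-step half-life, the time in which the side step halves target at the standing [substrate], is 110 min. At the charged [substrate] it is 16 min, shorter than in south-west and short against the run. Decay has a half-life of 7.9 h, long against the run. I therefore expect south-west to lead, and I reckon its share in two ways.

Each target lost to the side step gives a side product weighing two. If x goes that way and d decays, the share is (1 − x − d)/(1 + x).

First way: target made evenly waits 40.0 min on average, which gives

x = 22.3%, d = 5.67%, share = 58.9%.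

Second way: I divide the side rate by the enzyme rate. [Substrate] cancels except in the brake, leaving mean [target], which I take as a straight rise from nothing to what this way itself leaves at the end. That puts x on both sides, with the group a = k1([substrate] charged − [substrate] standing)(brake)/(twice the pseudo-first-order constant) = 0.215:

x = a(1 − d)/(1 + a) = 16.7%, share = 66.5%.

The two part, and the first way cheats. Its balance hands the enzyme the whole feed, though the side step eats substrate too, so its [substrate] is too high and its loss grows in step with that. The second way starts from the same [substrate], but carries it only in the brake and in the height of the rise, which pull against each other, so I commit to its figure, with x lower. I reckon neither other vessel.

The forecast names south-west, with 68.5%, 54.9% and 59.7% for south-west, east and south-east, noting of south-west's held substrate “which limits side reaction”. Its south-west figure stands above mine.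

The simulation gives south-west as best, with 68.2%, 54.9% and 60.0%.

The path from substrate + target to side product is the largest single effect in south-west's lead over east: with that path taken away, east minus south-west moves from −13 percentage points to −5.5 points. The 11.3% of the charge standing in south-west at 80.0 min gives a side-step half-life of 143 min, longer than the run. The neighbour charged with 5.0 × 10⁻⁶ M of enzyme ends with 41.5% of its substrate standing, so its half-life is 38.8 min, shorter than the run, and its share is 44.3%.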